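## Retrosynthetic overview

1. The target comes from fluoride desilylation of a tetrakis-silyl acid, made by acylating the C8 alkoxide of a saponified α-methylene 8,12-γ-lactone with silyl-protected (R)-3,4-dihydroxy-2-methylenebutanoyl chloride (from (R)-3-hydroxy-γ-butyrolactone).
2. The α-methylene lactone comes from iodolactonisation, deiodination and methylenation of a γ,δ-unsaturated amide, whose C7–C11 bond is made by an Eschenmoser–Claisen [3,3] shift from a C9 allylic alcohol.
3. The vinyl and 3-silyloxyprop-1-en-2-yl groups come from reduction, oxidation and double Wittig methylenation of the cis-fused γ-lactone left by the dienophile.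
4. The cis-6,9-diol comes from singlet-oxygen [4+2] addition to a cyclohexa-1,3-diene, itself from the Diels–Alder adduct of (S)-5-(silyloxymethyl)-3-methylbutenolide ((R)-glyceraldehyde acetonide) with 1-acetoxybutadiene, then palladium-catalysed elimination.
5. Ring order: butenolide, then the cyclohexene by Diels–Alder (the only ring of the target), then a transient endoperoxide, then a transient 8,12-γ-lactone that is opened before acylation.

Convention (one line): ring carbons of all intermediates carry elemane numbers (C10 quaternary, then C9, C8, C7, C6, C5; C1/C2 = vinyl; C4/C3/C15 = the C3 unit on C5; C11/C12/C13 = the C3 unit on C7); β is the face of the C10 methyl group, α the opposite face.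

## Route

Step 1
Reactants: 1 (4R)-2,2-dimethyl-1,3-dioxolane-4-carbaldehyde; 2 methyl 2-[bis(2,2,2-trifluoroethoxy)phosphoryl]propanoate
Product: 3 methyl (2Z)-3-[(4S)-2,2-dimethyl-1,3-dioxolan-4-yl]-2-methylprop-2-enoate
Conditions: KN(SiMe3)2, 18-crown-6, THF, −78 °C
Reagents that add atoms: none
Why: The Still–Gennari variant of the Horner–Wadsworth–Emmons olefination gives the Z-trisubstituted enoate under kinetic control at −78 °C without touching the bought stereocentre.

Step 2
Reactants: 3 methyl (2Z)-3-[(4S)-2,2-dimethyl-1,3-dioxolan-4-yl]-2-methylprop-2-enoate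
Product: 5 (5S)-5-[(tert-butyldimethylsilyloxy)methyl]-3-methylfuran-2(5H)-one, via butenolide alcohol 4 (not isolated)
Conditions: p-TsOH·H2O (cat.), MeOH/H2O, rt; evaporate; then TBSCl, imidazole, DMF, 0 °C → rt
Reagents that add atoms: tert-butyldimethylsilyl chloride, CC(C)(C)[Si](C)(C)Cl
Why: Acetonide hydrolysis frees the γ-hydroxyl, which lactonises onto the Z-ester (transesterification) to the butenolide, and the primary alcohol is then silylated, the stereocentre being carried over unchanged.

Step 3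
Reactants: 5 (5S)-5-[(tert-butyldimethylsilyloxy)methyl]-3-methylfuran-2(5H)-one; 6 (1E)-buta-1,3-dien-1-yl acetate
Product: 7 (3S)-3-[(tert-butyldimethylsilyloxy)methyl]-7a-methyl-1-oxo-1,3,3a,4,7,7a-hexahydro-2-benzofuran-7-yl acetate (cis-fused; H5 and C10-CH3 β; lactone α; 9α-OAc)
Conditions: 6 (5 equiv), BHT (cat.), toluene, sealed tube, 170 °C, 48 h
Reagents that add atoms: none
Why: In this thermal Diels–Alder cycloaddition the diene adds to the butenolide face anti to the CH2OTBS group, giving the cis-fused adduct and setting C5 and quaternary C10 from the bought stereocentre, while regio- and endo/exo isomers at the acetate carbon all converge in step 4.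

Step 4
Reactants: 7 Diels–Alder lactone acetate
Product: 8 (3S)-3-[(tert-butyldimethylsilyloxy)methyl]-7a-methyl-3a,7a-dihydro-2-benzofuran-1(3H)-one (cis-fused cyclohexa-1,3-diene; H5 and C10-CH3 β)
Conditions: Pd(PPh3)4 (5 mol %), Et3N, 1,4-dioxane, 100 °C
Reagents that add atoms: none
Why: Zerovalent palladium ionises the allylic acetate and β-hydride elimination (Tsuji–Trost-type elimination) can only give the C6=C7–C8=C9 diene because C10 is quaternary.

Step 5
Reactants: 8 cis-fused diene lactone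
Product: 10 6β,9β-dihydroxy lactone [(3S)-3-(TBSOCH2)-4,7-dihydroxy-7a-methyl-3a,4,7,7a-tetrahydro-2-benzofuran-1(3H)-one], via endoperoxide 9 (not isolated)
Conditions: O2, tetraphenylporphyrin (cat.), visible light, CH2Cl2, −20 °C; then thiourea, MeOH, rt
Reagents that add atoms: dioxygen, O=O
Why: Singlet-oxygen [4+2] cycloaddition takes place on the convex β face anti to the lactone ring and thiourea cleaves the O–O bond, so the C6 and C9 hydroxyls are both β and cis.

Step 6
Reactants: 10 6β,9β-diol lactone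
Product: 11 6β-(tert-butyldimethylsilyloxy)-9β-hydroxy lactone
Conditions: TBSCl (1.1 equiv), imidazole, DMF, −10 → 0 °C
Reagents that add atoms: tert-butyldimethylsilyl chloride, CC(C)(C)[Si](C)(C)Cl
Why: Silylation is sterically controlled, since the C9 hydroxyl is neopentylic and flanked by the cis C10 methyl group, so the C6 hydroxyl reacts first.

Step 7
Reactants: 11 6β-silyloxy-9β-hydroxy lactone
Product: 13 N,N-dimethyl-2-[(3S)-4-(TBSO)-3-(TBSOCH2)-7a-methyl-1-oxo-1,3,3a,4,5,7a-hexahydro-2-benzofuran-5-yl]acetamide (7β-CH2CONMe2; 6β-OTBS; C8=C9), via ketene N,O-acetal 12 (not isolated)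
Conditions: MeC(OMe)2NMe2 (5 equiv), xylene, 140 °C, MeOH distilled off
Reagents that add atoms: N,N-dimethylacetamide dimethyl acetal, CC(OC)(OC)N(C)C
Why: The Eschenmoser–Claisen [3,3]-sigmatropic rearrangement transfers the acetamide unit suprafacially from the 9β-oxygen to C7, forming the C7–C11 bond on the β face and moving the alkene to C8=C9.

Step 8
Reactants: 13 lactone amide
Product: 14 diol amide (C10: β-CH3 and α-CH2OH; C5: α-CH(OH)CH2OTBS with 4S; 6β-OTBS; 7β-CH2CONMe2; C8=C9)
Conditions: LiBH4, THF (MeOH, 1 equiv), 0 °C → rt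
Reagents that add atoms: none
Why: LiBH4 reduces the lactone to the diol chemoselectively, the tertiary amide and the silyl ethers being inert.

Step 9
Reactants: 14 diol amide
Product: 15 keto aldehyde amide (C10: β-CH3 and α-CHO; C5: α-C(=O)CH2OTBS)
Conditions: (COCl)2, DMSO, CH2Cl2, −78 °C; then Et3N, −78 → 0 °C
Reagents that add atoms: none
Why: Swern oxidation activates both hydroxyls before base is added, so the 1,4-diol gives the keto aldehyde without lactol or lactone formation, and C10 cannot epimerise while C5 sits in its favoured configuration.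

Step 10
Reactants: 15 keto aldehyde amide
Product: 16 triene amide (C10: β-CH3 and α-vinyl; C5: α-C(=CH2)CH2OTBS; 6β-OTBS; 7β-CH2CONMe2; C8=C9)
Conditions: Ph3PCH3Br, KN(SiMe3)2, THF, −78 °C → rt (substrate added to excess ylide)
Reagents that add atoms: methyltriphenylphosphonium bromide, C[P+](c1ccccc1)(c1ccccc1)c1ccccc1.[Br-]
Why: Double Wittig methylenation converts the aldehyde into the C10 vinyl group and the ketone into the 1,1-disubstituted alkene.

Step 11
Reactants: 16 triene amide
Product: 18 9α-iodo-8β,12-γ-lactone (cis-fused at C7–C8), via iminium lactone iodide 17 (not isolated)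
Conditions: I2 (3 equiv), THF/H2O (1:1), 0 °C → rt
Reagents that add atoms: iodine, II; water, O
Why: Iodolactonisation through the amide oxygen (5-exo, anti addition) places the C8 oxygen on the β face cis to the C7 side chain and iodine at C9 α, and water hydrolyses the iminium ether to the γ-lactone.

Step 12
Reactants: 18 iodolactone
Product: 19 8β,12-γ-lactone (C9 = CH2)
Conditions: Bu3SnH, AIBN (cat.), toluene, 80 °C
Reagents that add atoms: none
Why: Radical chain dehalogenation removes the secondary iodide, and none of the alkenes can trap the C9 radical in a favourable ring size.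

Step 13
Reactants: 19 γ-lactone
Product: 22 α-methylene-8β,12-γ-lactone, via Mannich base 20 (not isolated), via methiodide 21 (not isolated)
Conditions: LiN(iPr)2, THF, −78 °C; CH2=NMe2+ I−, −78 °C → rt; then MeI, MeOH, rt; then aq. NaHCO3, CH2Cl2
Reagents that add atoms: Eschenmoser's salt (N,N-dimethylmethyleneiminium iodide), C=[N+](C)C.[I-]
Why: A lactone-enolate Mannich reaction, N-methylation and Hofmann-type elimination install the exocyclic methylene at C11, the only enolisable position.

Step 14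
Reactants: 23 (4R)-4-hydroxyoxolan-2-one
Product: 26 (4R)-4-hydroxy-3-methylideneoxolan-2-one, via Mannich base 24 (not isolated), via methiodide 25 (not isolated)
Conditions: LiN(iPr)2 (2.2 equiv), THF, −78 °C; CH2=NMe2+ I−; AcOH (1 equiv); then MeI, MeOH, rt; then aq. NaHCO3
Reagents that add atoms: Eschenmoser's salt (N,N-dimethylmethyleneiminium iodide), C=[N+](C)C.[I-]
Why: The dianion of the β-hydroxy lactone (the alkoxide suppresses β-elimination) undergoes a Mannich reaction, and quaternisation–elimination gives the α-methylene lactone without touching the carbinol stereocentre.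

Step 15
Reactants: 26 (4R)-4-hydroxy-3-methylideneoxolan-2-one
Product: 29 (3R)-3,4-bis(tert-butyldimethylsilyloxy)-2-methylidenebutanoic acid, via lithium dihydroxy carboxylate 27 (not isolated), via tris-silyl derivative 28 (not isolated)
Conditions: LiOH, THF/H2O, 0 °C; evaporate; TBSCl (3.5 equiv), imidazole, DMF, rt; then AcOH/THF/H2O (3:1:1), rt, 1 h
Reagents that add atoms: lithium hydroxide, [Li+].[OH-]; tert-butyldimethylsilyl chloride, CC(C)(C)[Si](C)(C)Cl
Why: Saponification opens the lactone, exhaustive silylation caps both hydroxyls and the carboxylate, and only the labile silyl ester is hydrolysed.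

Step 16
Reactants: 29 (3R)-3,4-bis(tert-butyldimethylsilyloxy)-2-methylidenebutanoic acid
Product: 30 (3R)-3,4-bis(tert-butyldimethylsilyloxy)-2-methylidenebutanoyl chloride
Conditions: 1-chloro-N,N,2-trimethylprop-1-en-1-amine, CH2Cl2, 0 °C → rt; evaporate
Reagents that add atoms: 1-chloro-N,N,2-trimethylprop-1-en-1-amine (Ghosez's reagent), CC(C)=C(Cl)N(C)C
Why: Ghosez's reagent forms the acid chloride under neutral conditions that spare the silyl ethers and the acrylate.

Step 17
Reactants: 22 α-methylene-8β,12-γ-lactone; 30 (3R)-3,4-bis(tert-butyldimethylsilyloxy)-2-methylidenebutanoyl chloride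
Product: 32 tetrakis-TBS acid [8β-O-acyl; free C12 acid; 6β-OTBS; 15-OTBS; 3',4'-bis-OTBS], via lithium hydroxy carboxylate 31 (not isolated)
Conditions: LiOH (1.05 equiv), THF/H2O, 0 °C; evaporate, toluene azeotrope; LiN(SiMe3)2 (1.1 equiv), THF, −78 °C; 30 (1.2 equiv), −78 → −20 °C; cold 0.1 M HCl to pH 4
Reagents that add atoms: lithium hydroxide, [Li+].[OH-]
Why: Saponification opens the strained α-methylene γ-lactone with retention at C8, and the lithium alkoxide–carboxylate is then acylated kinetically on the far more nucleophilic alkoxide (alkoxide O-acylation), so C12 needs no ester protection.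

Step 18
Reactants: 32 tetrakis-TBS acid
Product: 33 2-[(1S,2S,3S,4S,6R)-6-{[(3R)-3,4-dihydroxy-2-methylidenebutanoyl]oxy}-4-ethenyl-2-hydroxy-3-(3-hydroxyprop-1-en-2-yl)-4-methylcyclohexyl]prop-2-enoic acid (target)
Conditions: HF·pyridine, pyridine, THF, 0 °C → rt; pH 5 phosphate work-up
Reagents that add atoms: none
Why: Buffered fluoride desilylation removes the four silyl ethers, the pyridine buffer keeping the carboxylic acid unactivated so that the 6-hydroxy acid does not lactonise.

## Compound list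

1 | (4R)-2,2-dimethyl-1,3-dioxolane-4-carbaldehyde | CC1(C)OC[C@H](C=O)O1 | starting material
2 | methyl 2-[bis(2,2,2-trifluoroethoxy)phosphoryl]propanoate | COC(=O)C(C)P(=O)(OCC(F)(F)F)OCC(F)(F)F | starting material
3 | methyl (2Z)-3-[(4S)-2,2-dimethyl-1,3-dioxolan-4-yl]-2-methylprop-2-enoate | CC1(C)OC[C@H](/C=C(/C)C(=O)OC)O1 | intermediate
4 | (5S)-5-(hydroxymethyl)-3-methylfuran-2(5H)-one | CC1=C[C@@H](CO)OC1=O | intermediate (not isolated)
5 | (5S)-5-[(tert-butyldimethylsilyloxy)methyl]-3-methylfuran-2(5H)-one | CC1=C[C@@H](CO[Si](C)(C)C(C)(C)C)OC1=O | intermediate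
6 | (1E)-buta-1,3-dien-1-yl acetate | CC(=O)O/C=C/C=C | starting material
7 | cis-fused Diels–Alder lactone acetate (9α-OAc, C7=C8) | O=C1O[C@H](CO[Si](C)(C)C(C)(C)C)[C@H]2CC=C[C@@H](OC(C)=O)[C@@]12C | intermediate
8 | cis-fused cyclohexa-1,3-diene lactone | O=C1O[C@H](CO[Si](C)(C)C(C)(C)C)[C@H]2C=CC=C[C@@]12C | intermediate
9 | 6β,9β-endoperoxide lactone | O=C1O[C@H](CO[Si](C)(C)C(C)(C)C)[C@H]2[C@H]3C=C[C@H](OO3)[C@@]12C | intermediate (not isolated)
10 | 6β,9β-dihydroxy lactone | O=C1O[C@H](CO[Si](C)(C)C(C)(C)C)[C@H]2[C@H](O)C=C[C@H](O)[C@@]12C | intermediate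
11 | 6β-silyloxy-9β-hydroxy lactone | O=C1O[C@H](CO[Si](C)(C)C(C)(C)C)[C@H]2[C@H](O[Si](C)(C)C(C)(C)C)C=C[C@H](O)[C@@]12C | intermediate
12 | 9β-O-[1-(dimethylamino)ethenyl] ketene N,O-acetal | O=C1O[C@H](CO[Si](C)(C)C(C)(C)C)[C@H]2[C@H](O[Si](C)(C)C(C)(C)C)C=C[C@H](OC(=C)N(C)C)[C@@]12C | intermediate (not isolated)
13 | lactone amide (7β-CH2CONMe2, C8=C9) | O=C1O[C@H](CO[Si](C)(C)C(C)(C)C)[C@H]2[C@H](O[Si](C)(C)C(C)(C)C)[C@H](CC(=O)N(C)C)C=C[C@@]12C | intermediate
14 | diol amide | OC[C@]1(C)C=C[C@@H](CC(=O)N(C)C)[C@@H](O[Si](C)(C)C(C)(C)C)[C@@H]1[C@H](O)CO[Si](C)(C)C(C)(C)C | intermediate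
15 | keto aldehyde amide | O=C[C@]1(C)C=C[C@@H](CC(=O)N(C)C)[C@@H](O[Si](C)(C)C(C)(C)C)[C@@H]1C(=O)CO[Si](C)(C)C(C)(C)C | intermediate
16 | triene amide | C=C[C@]1(C)C=C[C@@H](CC(=O)N(C)C)[C@@H](O[Si](C)(C)C(C)(C)C)[C@@H]1C(=C)CO[Si](C)(C)C(C)(C)C | intermediate
17 | 9α-iodo iminium lactone iodide | C=C[C@]1(C)[C@H](I)[C@H]2OC(=[N+](C)C)C[C@H]2[C@@H](O[Si](C)(C)C(C)(C)C)[C@@H]1C(=C)CO[Si](C)(C)C(C)(C)C.[I-] | intermediate (not isolated)
18 | 9α-iodo-8β,12-γ-lactone | C=C[C@]1(C)[C@H](I)[C@H]2OC(=O)C[C@H]2[C@@H](O[Si](C)(C)C(C)(C)C)[C@@H]1C(=C)CO[Si](C)(C)C(C)(C)C | intermediate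
19 | 8β,12-γ-lactone | C=C[C@]1(C)C[C@H]2OC(=O)C[C@H]2[C@@H](O[Si](C)(C)C(C)(C)C)[C@@H]1C(=C)CO[Si](C)(C)C(C)(C)C | intermediate
20 | 11-(dimethylaminomethyl) lactone (Mannich base, C11 configuration immaterial) | C=C[C@]1(C)C[C@H]2OC(=O)C(CN(C)C)[C@H]2[C@@H](O[Si](C)(C)C(C)(C)C)[C@@H]1C(=C)CO[Si](C)(C)C(C)(C)C | intermediate (not isolated)
21 | 11-(trimethylammoniomethyl) lactone iodide | C=C[C@]1(C)C[C@H]2OC(=O)C(C[N+](C)(C)C)[C@H]2[C@@H](O[Si](C)(C)C(C)(C)C)[C@@H]1C(=C)CO[Si](C)(C)C(C)(C)C.[I-] | intermediate (not isolated)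
22 | α-methylene-8β,12-γ-lactone | C=C[C@]1(C)C[C@H]2OC(=O)C(=C)[C@H]2[C@@H](O[Si](C)(C)C(C)(C)C)[C@@H]1C(=C)CO[Si](C)(C)C(C)(C)C | intermediate
23 | (4R)-4-hydroxyoxolan-2-one | O=C1C[C@@H](O)CO1 | starting material
24 | (4R)-3-[(dimethylamino)methyl]-4-hydroxyoxolan-2-one (C3 configuration immaterial) | O=C1OC[C@H](O)C1CN(C)C | intermediate (not isolated)
25 | methiodide of 24 | O=C1OC[C@H](O)C1C[N+](C)(C)C.[I-] | intermediate (not isolated)
26 | (4R)-4-hydroxy-3-methylideneoxolan-2-one | O=C1OC[C@H](O)C1=C | intermediate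
27 | lithium (3R)-3,4-dihydroxy-2-methylidenebutanoate | C=C(C(=O)[O-])[C@@H](O)CO.[Li+] | intermediate (not isolated)
28 | tert-butyldimethylsilyl (3R)-3,4-bis(tert-butyldimethylsilyloxy)-2-methylidenebutanoate | C=C(C(=O)O[Si](C)(C)C(C)(C)C)[C@@H](O[Si](C)(C)C(C)(C)C)CO[Si](C)(C)C(C)(C)C | intermediate (not isolated)
29 | (3R)-3,4-bis(tert-butyldimethylsilyloxy)-2-methylidenebutanoic acid | C=C(C(=O)O)[C@@H](O[Si](C)(C)C(C)(C)C)CO[Si](C)(C)C(C)(C)C | intermediate
30 | (3R)-3,4-bis(tert-butyldimethylsilyloxy)-2-methylidenebutanoyl chloride | C=C(C(Cl)=O)[C@@H](O[Si](C)(C)C(C)(C)C)CO[Si](C)(C)C(C)(C)C | intermediate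
31 | lithium 8β-hydroxy carboxylate | C=C[C@]1(C)C[C@@H](O)[C@@H](C(=C)C(=O)[O-])[C@@H](O[Si](C)(C)C(C)(C)C)[C@@H]1C(=C)CO[Si](C)(C)C(C)(C)C.[Li+] | intermediate (not isolated)
32 | tetrakis-TBS acid | C=C[C@]1(C)C[C@@H](OC(=O)C(=C)[C@@H](O[Si](C)(C)C(C)(C)C)CO[Si](C)(C)C(C)(C)C)[C@@H](C(=C)C(=O)O)[C@@H](O[Si](C)(C)C(C)(C)C)[C@@H]1C(=C)CO[Si](C)(C)C(C)(C)C | intermediate
33 | 2-[(1S,2S,3S,4S,6R)-6-{[(3R)-3,4-dihydroxy-2-methylidenebutanoyl]oxy}-4-ethenyl-2-hydroxy-3-(3-hydroxyprop-1-en-2-yl)-4-methylcyclohexyl]prop-2-enoic acid | C=C[C@]1(C)C[C@@H](OC(=O)C(=C)[C@@H](O)CO)[C@@H](C(=C)C(=O)O)[C@@H](O)[C@@H]1C(=C)CO | target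

## Step count and weak points

Total step count: 18. Longest linear sequence: 15 steps (steps 1–13, 17, 18).

The three steps most likely to fail are steps 3, 17 and 18.

Step 3 is risky because a trisubstituted α-methylbutenolide is a sluggish dienophile and 1-acetoxybutadiene polymerises at the temperature needed. The fallback sets out from 5 and uses buta-1,3-diene itself (toluene, 210 °C, sealed tube), which gives with the same facial control the cis-fused cyclohexene lactone F1. Bromine in CH2Cl2 at −78 °C adds to the only alkene to give the trans-7,8-dibromide F2, and double dehydrobromination with DBU in hot toluene returns to the route at diene 8.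

Step 17 is risky because the hydroxy carboxylate must be dried without relactonising and the alkoxide must be acylated in the presence of a carboxylate. The fallback sets out from 22: saponify with LiOH and alkylate the carboxylate with allyl bromide in DMF to give the 8β-hydroxy allyl ester F3. Esterify its C8 hydroxyl with acid 29 under Yamaguchi conditions (2,4,6-trichlorobenzoyl chloride, Et3N, DMAP, toluene) to give the fully protected allyl ester F4, then remove the allyl group with Pd(PPh3)4 and morpholine to rejoin the route at 32.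

Step 18 is risky because the freed 6β-hydroxyl sits cis to the C7 acrylic acid and may close the γ-lactone under acidic fluoride. The fallback sets out from 32 and accepts this: aqueous HF in MeCN removes all silyl groups and closes the ring to the 6β,12-olide F5. One equivalent of LiOH in THF/H2O at 0 °C then opens the strained α-methylene γ-lactone faster than the hindered C8 acrylate ester, and careful acidification to pH 5 arrives at 33.

## Further compounds

F1 | step 3 | cis-fused cyclohexene lactone (butadiene adduct of 5) | O=C1O[C@H](CO[Si](C)(C)C(C)(C)C)[C@H]2CC=CC[C@@]12C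
F2 | step 3 | trans-7,8-dibromide of F1 (7β,8α shown) | O=C1O[C@H](CO[Si](C)(C)C(C)(C)C)[C@H]2C[C@H](Br)[C@@H](Br)C[C@@]12C
F3 | step 17 | 8β-hydroxy allyl ester | C=C[C@]1(C)C[C@@H](O)[C@@H](C(=C)C(=O)OCC=C)[C@@H](O[Si](C)(C)C(C)(C)C)[C@@H]1C(=C)CO[Si](C)(C)C(C)(C)C
F4 | step 17 | allyl ester of 32 | C=C[C@]1(C)C[C@@H](OC(=O)C(=C)[C@@H](O[Si](C)(C)C(C)(C)C)CO[Si](C)(C)C(C)(C)C)[C@@H](C(=C)C(=O)OCC=C)[C@@H](O[Si](C)(C)C(C)(C)C)[C@@H]1C(=C)CO[Si](C)(C)C(C)(C)C
F5 | step 18 | 6β,12-olide of the target (cis-fused α-methylene γ-lactone) | C=C[C@]1(C)C[C@@H](OC(=O)C(=C)[C@@H](O)CO)[C@H]2C(=C)C(=O)O[C@H]2[C@@H]1C(=C)CO
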